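**Strategy.** The ten-membered ring C1–C10 hides a cyclohexane: if C5 and C10 are joined, atoms C5–C10 form a six-membered ring that already holds C8 and C9, while C4=C3 (on C5) and C1=C2 (on C10) become two alkenyl arms on neighbouring carbons. The route therefore builds that cyclohexanol from Hagemann's ester and expands it by an anionic oxy-Cope rearrangement, which forms C2–C3 and breaks C5–C10 in one operation and leaves the C5 ketone, C4 ester and a ring alkene. The precursor is a trans-1-(acrylat-2-yl)-2-vinylcyclohexanol with tert-butyl esters and a ketal-masked furyl ketone; dehydrogenation, alkene conjugation, methylenation and one acid treatment finish the diacid.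

Key step: step 14

Remark on locants: C1–C20 are the target's (ring C1–C10; C17 on C8 and C18 on C4 are the carboxyl carbons; C19 is the methylidene on C5; C20 the methyl on C9; C11–C12 the side chain); ten-membered compounds are named with these locants, cyclohexanes with ring locants.
Remark on stereochemistry: compounds 1, 4, 10, 11 and 16 are racemic; the SMILES of 4, 10 and 11 show the enantiomer that is carried on.
Assumption: pig liver esterase is taken to hydrolyse the (1R,2R,3R) enantiomer of 11 faster; if it prefers the antipode, the recovered ester is the wanted material and is saponified before step 6.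

**Route**

Step 1
Reactants: 1 ethyl 2-methyl-4-oxocyclohex-2-ene-1-carboxylate (Hagemann's ester); 2 (1,3-dioxolan-2-ylmethyl)magnesium bromide
Product: 4 ethyl rac-(1R,2R)-2-(1,3-dioxolan-2-ylmethyl)-2-methyl-4-(trimethylsilyloxy)cyclohex-3-ene-1-carboxylate, via bromomagnesium bis(1,3-dioxolan-2-ylmethyl)cuprate 3 (not isolated)
Conditions: 2 (2 equiv), CuBr·SMe2 (1 equiv), THF, −40 °C; then Me3SiCl, 1, −78 → −30 °C; Et3N, cold aq. NaHCO3
Reagents that add atoms: chlorotrimethylsilane, C[Si](C)(C)Cl
Why: The Me3SiCl-accelerated conjugate addition of the weakly basic organocopper reagent to the β,β-disubstituted enone should create quaternary C9 with the acetal chain entering anti to the C8 ester (ester and C20 methyl cis), and O-silylation of the enolate fixes the C5=C10 enol ether that marks C10 for the next bond.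

Step 2
Reactants: 5 diphenyl diselenide; 6 2-bromo-1,1-diethoxyethane
Product: 9 2-(phenylselanyl)acetaldehyde, via sodium benzeneselenolate 7 (not isolated), via (2,2-diethoxyethyl)(phenyl)selane 8 (not isolated)
Conditions: NaBH4, EtOH, 0 °C; 6, reflux; then 1 M HCl, THF, 23 °C
Reagents that add atoms: water, O
Why: Borohydride cleavage of the diselenide gives the selenolate, which displaces the primary bromide (SN2), and acid hydrolysis of the acetal releases the aldehyde.

Step 3
Reactants: 4 silyl enol ether; 9 2-(phenylselanyl)acetaldehyde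
Product: 10 ethyl rac-(1R,2R,3S)-2-(1,3-dioxolan-2-ylmethyl)-3-[1-hydroxy-2-(phenylselanyl)ethyl]-2-methyl-4-oxocyclohexane-1-carboxylate (both carbinol epimers)
Conditions: BF3·OEt2, CH2Cl2, −78 °C; aq. NaHCO3
Reagents that add atoms: none
Why: Mukaiyama aldol addition of the regiodefined silyl enol ether forms the C10–C1 bond only at C10 (never at C6), the aldehyde approaching the face opposite the larger dioxolanylmethyl group on C9 and therefore cis to the C20 methyl.

Step 4
Reactants: 10 β-hydroxy selenide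
Product: 11 ethyl rac-(1R,2R,3R)-2-(1,3-dioxolan-2-ylmethyl)-3-ethenyl-2-methyl-4-oxocyclohexane-1-carboxylate
Conditions: MeSO2Cl, Et3N, CH2Cl2, −20 → 0 °C
Reagents that add atoms: none
Why: Mesylation of the β-hydroxy selenide triggers selenium-assisted anti-elimination through the seleniranium ion (the classical α-vinylation of ketones with a 2-selanyl aldehyde), which gives the terminal alkene from either carbinol epimer without involving C10–H, so the β,γ-unsaturated ketone is not conjugated.

Step 5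
Reactants: 11 racemic vinyl keto ester
Product: 12 (1R,2R,3R)-2-(1,3-dioxolan-2-ylmethyl)-3-ethenyl-2-methyl-4-oxocyclohexane-1-carboxylic acid
Conditions: pig liver esterase, phosphate buffer pH 7.5, acetone (10%), 25 °C, stopped near half conversion; NaHCO3 extraction
Reagents that add atoms: water, O
Why: Enzymatic kinetic resolution by enantioselective ester hydrolysis should release one enantiomer as the acid, which is separated by extraction from the unreacted (1S,2S,3S) ester, and the neutral medium spares the acetal and the β,γ-unsaturated ketone.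

Step 6
Reactants: 12 resolved acid
Product: 13 tert-butyl (1R,2R,3R)-2-(1,3-dioxolan-2-ylmethyl)-3-ethenyl-2-methyl-4-oxocyclohexane-1-carboxylate
Conditions: tert-butyl 2,2,2-trichloroacetimidate, CH2Cl2/cyclohexane, 23 °C
Reagents that add atoms: tert-butyl 2,2,2-trichloroacetimidate, CC(C)(C)OC(=N)C(Cl)(Cl)Cl
Why: The acid protonates the imidate and is tert-butylated without base (imidate esterification), giving a C8 ester that resists attack by the later C5 alkoxide and falls to acid at the end.

Step 7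
Reactants: 14 tert-butyl propanoate
Product: 16 tert-butyl 2-(phenylselanyl)propanoate, via lithium propanoate enolate 15 (not isolated)
Conditions: LiN(iPr)2, THF, −78 °C; cannulated into PhSeCl, THF, −78 °C; aq. NH4Cl
Reagents that add atoms: benzeneselenenyl chloride, Cl[Se]c1ccccc1
Why: Kinetic deprotonation gives the ester enolate, which is selenenylated on carbon at once by PhSeCl (α-selenenylation of an ester enolate), and inverse addition keeps the electrophile in excess so that the more acidic product is not deprotonated and selenenylated a second time.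

Step 8
Reactants: 13 vinyl ketone; 16 tert-butyl 2-(phenylselanyl)propanoate
Product: 19 tert-butyl (1R,2R,3R,4S)-4-[1-(tert-butoxy)-1-oxo-2-(phenylselanyl)propan-2-yl]-2-(1,3-dioxolan-2-ylmethyl)-3-ethenyl-4-hydroxy-2-methylcyclohexane-1-carboxylate (epimers at the selenium-bearing carbon), via lithium selanyl ester enolate 17 (not isolated), via dichlorocerium ester enolate 18 (not isolated)
Conditions: 16, LiN(iPr)2, THF, −78 °C; CeCl3, −78 °C; then 13, −78 °C; AcOH, −78 °C
Reagents that add atoms: none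
Why: Aldol addition of the α-selanyl ester enolate, made less basic by transmetalation to cerium so that addition outruns enolisation, should occur by equatorial attack on C5 because the axial C20 methyl on C9 blocks the axial path, which places the hydroxyl axial (cis to C20) and the ester arm equatorial and trans to the equatorial C10 vinyl group.

Step 9
Reactants: 19 aldol selenide
Product: 21 tert-butyl (1R,2R,3R,4S)-4-[3-(tert-butoxy)-3-oxoprop-1-en-2-yl]-2-(1,3-dioxolan-2-ylmethyl)-3-ethenyl-4-hydroxy-2-methylcyclohexane-1-carboxylate, via selenoxide 20 (not isolated)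
Conditions: 30% H2O2, pyridine, CH2Cl2, 0 → 23 °C
Reagents that add atoms: none
Why: Selenoxide syn-elimination can only take a hydrogen from the methyl group because C5 bears none, so the 2-substituted acrylate forms regiospecifically and both selenide epimers converge.

Step 10
Reactants: 21 acrylate carbinol
Product: 22 tert-butyl (1R,2R,3R,4S)-4-[3-(tert-butoxy)-3-oxoprop-1-en-2-yl]-3-ethenyl-4-hydroxy-2-methyl-2-(2-oxoethyl)cyclohexane-1-carboxylate
Conditions: 1 M HCl, THF, 23 °C
Reagents that add atoms: water, O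
Why: Acid hydrolysis of the dioxolane acetal frees the C12 aldehyde while the tert-butyl esters and the electron-poor tertiary allylic alcohol tolerate dilute aqueous acid, and the trans relation of O5 and C11 rules out lactol formation.

Step 11
Reactants: 22 aldehyde; 23 3-bromofuran
Product: 26 tert-butyl (1R,2R,3R,4S)-4-[3-(tert-butoxy)-3-oxoprop-1-en-2-yl]-3-ethenyl-2-[2-(furan-3-yl)-2-hydroxyethyl]-4-hydroxy-2-methylcyclohexane-1-carboxylate (C12 epimers), via 3-furyllithium 24 (not isolated), via 3-furyltitanium triisopropoxide 25 (not isolated)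
Conditions: 23, n-BuLi, THF, −78 °C; ClTi(OiPr)3, −78 °C; then 22, −78 → 0 °C
Reagents that add atoms: none
Why: Bromine–lithium exchange and transmetalation give an aryltitanium reagent that adds to aldehydes but neither to tert-butyl esters nor conjugatively to the acrylate, so the furan is attached at C12 chemoselectively.

Step 12
Reactants: 26 diol
Product: 27 tert-butyl (1R,2R,3R,4S)-4-[3-(tert-butoxy)-3-oxoprop-1-en-2-yl]-3-ethenyl-2-[2-(furan-3-yl)-2-oxoethyl]-4-hydroxy-2-methylcyclohexane-1-carboxylate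
Conditions: MnO2, CH2Cl2, 23 °C
Reagents that add atoms: none
Why: MnO2 oxidises the activated furyl carbinol to the aryl ketone, cannot touch the tertiary C5 alcohol, and merges the C12 epimers.

Step 13
Reactants: 27 furyl ketone
Product: 28 tert-butyl (1R,2R,3R,4S)-4-[3-(tert-butoxy)-3-oxoprop-1-en-2-yl]-3-ethenyl-2-{[2-(furan-3-yl)-1,3-dioxolan-2-yl]methyl}-4-hydroxy-2-methylcyclohexane-1-carboxylate
Conditions: Me3SiOCH2CH2OSiMe3, Me3SiOTf (cat.), CH2Cl2, −78 → −20 °C; pyridine; K2CO3, MeOH
Reagents that add atoms: 1,2-bis(trimethylsilyloxy)ethane, C[Si](C)(C)OCCO[Si](C)(C)C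
Why: Noyori ketalisation masks the only ketone now present (C5 is a carbinol, so no second carbonyl competes) under aprotic low-temperature conditions that spare the tert-butyl esters and the furan, and the methanolic carbonate removes any silyl ether formed on O5.

Step 14
Reactants: 28 trans-1-(acrylat-2-yl)-2-vinylcyclohexanol
Product: 31 di-tert-butyl (1(10)E,8R,9R)-9-{[2-(furan-3-yl)-1,3-dioxolan-2-yl]methyl}-9-methyl-5-oxocyclodec-1(10)-ene-4,8-dicarboxylate (C4 epimers), via potassium alkoxide 29 (not isolated), via potassium enolate 30 (not isolated)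
Conditions: KN(SiMe3)2 (1.05 equiv), 18-crown-6, THF (0.02 M), −78 → 0 °C; AcOH, −78 °C
Reagents that add atoms: none
Why: Deprotonation gives the crown-separated alkoxide 29, whose oxyanion weakens the C5–C10 bond, and a concerted [3,3]-sigmatropic shift joins C2 to C3 as C5–C10 breaks, giving enolate 30 and, on quench, 31; the closest known reaction is the anionic oxy-Cope ring expansion of trans-1,2-dialkenylcyclohexanols to cyclodec-5-enones. The ten-membered ring is not closed end to end but arises by four-carbon expansion of ring C5–C10 through a six-membered chair transition state fused to the cyclohexane. No lasting stereocentre is made: C5 and C10 become trigonal, C4 is an epimerisable β-keto ester carbon that is later made trigonal, and C8 and C9 are untouched, while the E geometry of C1=C10 follows from the chair with C9 pseudo-equatorial. The step needs the two arms trans-diequatorial, which step 8 secures by equatorial attack opposite the axial C20 methyl next to an equatorial vinyl group. It also needs the alkoxide to rearrange and not to attack a carbonyl, which the tert-butyl ester on C8 (cis-1,4 to O5) and the tert-butyl acrylate secure. The ester on C4 stabilises the developing enolate, which lowers the barrier and makes the step irreversible.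

Step 15
Reactants: 31 β-keto ester
Product: 33 di-tert-butyl (1(10)E,8R,9R)-9-{[2-(furan-3-yl)-1,3-dioxolan-2-yl]methyl}-9-methyl-5-oxo-4-(phenylselanyl)cyclodec-1(10)-ene-4,8-dicarboxylate (C4 epimers), via sodium enolate 32 (not isolated)
Conditions: NaH (1 equiv), THF, 0 °C; PhSeCl, −78 °C
Reagents that add atoms: benzeneselenenyl chloride, Cl[Se]c1ccccc1
Why: One equivalent of NaH deprotonates only C4, and the preformed β-keto ester enolate is selenenylated on carbon at −78 °C far faster than PhSeCl can add to the ring alkene.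

Step 16
Reactants: 33 α-selanyl keto ester
Product: 36 di-tert-butyl (1Z,3E,8R,9S)-9-{[2-(furan-3-yl)-1,3-dioxolan-2-yl]methyl}-9-methyl-5-oxocyclodeca-1,3-diene-4,8-dicarboxylate, via selenoxide 34 (not isolated), via skipped dienyl keto ester 35 (not isolated)
Conditions: mCPBA (1 equiv), CH2Cl2, −78 °C; Et3N, −78 → 23 °C; DBU (0.2 equiv), 23 °C
Reagents that add atoms: none
Why: Selenoxide syn-elimination can reach only the C3 hydrogens and gives the C3=C4 alkylidene keto ester 35, whose doubly allylic, vinylogously acidic C2 hydrogens are then shuttled by the amine base to C10, so that C1=C10 moves to C1=C2 and the dienylidene dicarbonyl should settle under thermodynamic control in the fully conjugated form with both ring double bonds cis.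

Step 17
Reactants: 36 dienyl keto ester
Product: 37 di-tert-butyl (1Z,3E,8R,9S)-9-{[2-(furan-3-yl)-1,3-dioxolan-2-yl]methyl}-9-methyl-5-methylidenecyclodeca-1,3-diene-4,8-dicarboxylate
Conditions: Cp2Ti(CH3)2, toluene/THF, 65 °C, dark
Reagents that add atoms: dimethyltitanocene Cp2Ti(CH3)2, [CH3-].[CH3-].[Ti+4].c1cc[cH-]c1.c1cc[cH-]c1
Why: Petasis methylenation through Cp2Ti=CH2 turns the C5 ketone into the C19 methylidene without base, so C6, C10 and the C8 centre are untouched, while the hindered tert-butyl esters react far more slowly and the ketal hides the only other ketone.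

Step 18
Reactants: 37 triene diester ketal
Product: 38 (1Z,3E,8R,9S)-9-[2-(furan-3-yl)-2-oxoethyl]-9-methyl-5-methylidenecyclodeca-1,3-diene-4,8-dicarboxylic acid (CNP0137484.1)
Conditions: CF3CO2H, CH2Cl2, H2O, 0 → 23 °C
Reagents that add atoms: water, O
Why: Acidolysis removes both tert-butyl esters as isobutene and hydrolyses the dioxolane in one operation, the electron-poor triene and the 3-acylfuran being poor partners for protonation, so no basic hydrolysis that could epimerise C8 or move the double bonds is needed.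

**Compound list**

1 | ethyl 2-methyl-4-oxocyclohex-2-ene-1-carboxylate (Hagemann's ester, racemic) | CCOC(=O)C1CCC(=O)C=C1C | starting material
2 | (1,3-dioxolan-2-ylmethyl)magnesium bromide | Br[Mg]CC1OCCO1 | starting material
3 | bromomagnesium bis(1,3-dioxolan-2-ylmethyl)cuprate | Br[Mg+].[Cu-](CC1OCCO1)CC1OCCO1 | intermediate
4 | ethyl rac-(1R,2R)-2-(1,3-dioxolan-2-ylmethyl)-2-methyl-4-(trimethylsilyloxy)cyclohex-3-ene-1-carboxylate | C[Si](C)(C)OC=1CC[C@@H](C(=O)OCC)[C@](C)(CC2OCCO2)C=1 | intermediate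
5 | diphenyl diselenide | c1ccccc1[Se][Se]c1ccccc1 | starting material
6 | 2-bromo-1,1-diethoxyethane | CCOC(CBr)OCC | starting material
7 | sodium benzeneselenolate | [Na+].[Se-]c1ccccc1 | intermediate
8 | (2,2-diethoxyethyl)(phenyl)selane | CCOC(C[Se]c1ccccc1)OCC | intermediate
9 | 2-(phenylselanyl)acetaldehyde | O=CC[Se]c1ccccc1 | intermediate
10 | ethyl rac-(1R,2R,3S)-2-(1,3-dioxolan-2-ylmethyl)-3-[1-hydroxy-2-(phenylselanyl)ethyl]-2-methyl-4-oxocyclohexane-1-carboxylate (carbinol epimers) | O=C1CC[C@@H](C(=O)OCC)[C@](C)(CC2OCCO2)[C@H]1C(O)C[Se]c3ccccc3 | intermediate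
11 | ethyl rac-(1R,2R,3R)-2-(1,3-dioxolan-2-ylmethyl)-3-ethenyl-2-methyl-4-oxocyclohexane-1-carboxylate | O=C1CC[C@@H](C(=O)OCC)[C@](C)(CC2OCCO2)[C@H]1C=C | intermediate
12 | (1R,2R,3R)-2-(1,3-dioxolan-2-ylmethyl)-3-ethenyl-2-methyl-4-oxocyclohexane-1-carboxylic acid | O=C1CC[C@@H](C(=O)O)[C@](C)(CC2OCCO2)[C@H]1C=C | intermediate
13 | tert-butyl (1R,2R,3R)-2-(1,3-dioxolan-2-ylmethyl)-3-ethenyl-2-methyl-4-oxocyclohexane-1-carboxylate | O=C1CC[C@@H](C(=O)OC(C)(C)C)[C@](C)(CC2OCCO2)[C@H]1C=C | intermediate
14 | tert-butyl propanoate | CCC(=O)OC(C)(C)C | starting material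
15 | lithium enolate of tert-butyl propanoate | [Li+].[O-]C(OC(C)(C)C)=CC | intermediate
16 | tert-butyl 2-(phenylselanyl)propanoate (racemic) | CC([Se]c1ccccc1)C(=O)OC(C)(C)C | intermediate
17 | lithium enolate of 16 | [Li+].[O-]C(OC(C)(C)C)=C(C)[Se]c1ccccc1 | intermediate
18 | dichlorocerium enolate of 16 | Cl[Ce](Cl)OC(OC(C)(C)C)=C(C)[Se]c1ccccc1 | intermediate
19 | tert-butyl (1R,2R,3R,4S)-4-[1-(tert-butoxy)-1-oxo-2-(phenylselanyl)propan-2-yl]-2-(1,3-dioxolan-2-ylmethyl)-3-ethenyl-4-hydroxy-2-methylcyclohexane-1-carboxylate (epimers at the Se-bearing carbon) | O[C@@]1(C(C)([Se]c3ccccc3)C(=O)OC(C)(C)C)CC[C@@H](C(=O)OC(C)(C)C)[C@](C)(CC2OCCO2)[C@H]1C=C | intermediate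
20 | selenoxide of 19 | O[C@@]1(C(C)([Se](=O)c3ccccc3)C(=O)OC(C)(C)C)CC[C@@H](C(=O)OC(C)(C)C)[C@](C)(CC2OCCO2)[C@H]1C=C | intermediate
21 | tert-butyl (1R,2R,3R,4S)-4-[3-(tert-butoxy)-3-oxoprop-1-en-2-yl]-2-(1,3-dioxolan-2-ylmethyl)-3-ethenyl-4-hydroxy-2-methylcyclohexane-1-carboxylate | O[C@@]1(C(=C)C(=O)OC(C)(C)C)CC[C@@H](C(=O)OC(C)(C)C)[C@](C)(CC2OCCO2)[C@H]1C=C | intermediate
22 | tert-butyl (1R,2R,3R,4S)-4-[3-(tert-butoxy)-3-oxoprop-1-en-2-yl]-3-ethenyl-4-hydroxy-2-methyl-2-(2-oxoethyl)cyclohexane-1-carboxylate | O[C@@]1(C(=C)C(=O)OC(C)(C)C)CC[C@@H](C(=O)OC(C)(C)C)[C@](C)(CC=O)[C@H]1C=C | intermediate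
23 | 3-bromofuran | Brc1ccoc1 | starting material
24 | 3-furyllithium | [Li]c1ccoc1 | intermediate
25 | 3-furyltitanium triisopropoxide | CC(C)O[Ti](OC(C)C)(OC(C)C)c1ccoc1 | intermediate
26 | tert-butyl (1R,2R,3R,4S)-4-[3-(tert-butoxy)-3-oxoprop-1-en-2-yl]-3-ethenyl-2-[2-(furan-3-yl)-2-hydroxyethyl]-4-hydroxy-2-methylcyclohexane-1-carboxylate (C12 epimers) | O[C@@]1(C(=C)C(=O)OC(C)(C)C)CC[C@@H](C(=O)OC(C)(C)C)[C@](C)(CC(O)c2ccoc2)[C@H]1C=C | intermediate
27 | tert-butyl (1R,2R,3R,4S)-4-[3-(tert-butoxy)-3-oxoprop-1-en-2-yl]-3-ethenyl-2-[2-(furan-3-yl)-2-oxoethyl]-4-hydroxy-2-methylcyclohexane-1-carboxylate | O[C@@]1(C(=C)C(=O)OC(C)(C)C)CC[C@@H](C(=O)OC(C)(C)C)[C@](C)(CC(=O)c2ccoc2)[C@H]1C=C | intermediate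
28 | tert-butyl (1R,2R,3R,4S)-4-[3-(tert-butoxy)-3-oxoprop-1-en-2-yl]-3-ethenyl-2-{[2-(furan-3-yl)-1,3-dioxolan-2-yl]methyl}-4-hydroxy-2-methylcyclohexane-1-carboxylate | O[C@@]1(C(=C)C(=O)OC(C)(C)C)CC[C@@H](C(=O)OC(C)(C)C)[C@](C)(CC2(c3ccoc3)OCCO2)[C@H]1C=C | intermediate
29 | potassium alkoxide of 28 | [K+].[O-][C@@]1(C(=C)C(=O)OC(C)(C)C)CC[C@@H](C(=O)OC(C)(C)C)[C@](C)(CC2(c3ccoc3)OCCO2)[C@H]1C=C | intermediate
30 | potassium enolate of 31 | [K+].[O-]C=1CC[C@@H](C(=O)OC(C)(C)C)[C@](C)(CC2(c3ccoc3)OCCO2)/C=C/CCC=1C(=O)OC(C)(C)C | intermediate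
31 | di-tert-butyl (1(10)E,8R,9R)-9-{[2-(furan-3-yl)-1,3-dioxolan-2-yl]methyl}-9-methyl-5-oxocyclodec-1(10)-ene-4,8-dicarboxylate (C4 epimers) | O=C1CC[C@@H](C(=O)OC(C)(C)C)[C@](C)(CC2(c3ccoc3)OCCO2)/C=C/CCC1C(=O)OC(C)(C)C | intermediate
32 | sodium enolate of 31 | [Na+].[O-]C=1CC[C@@H](C(=O)OC(C)(C)C)[C@](C)(CC2(c3ccoc3)OCCO2)/C=C/CCC=1C(=O)OC(C)(C)C | intermediate
33 | di-tert-butyl (1(10)E,8R,9R)-9-{[2-(furan-3-yl)-1,3-dioxolan-2-yl]methyl}-9-methyl-5-oxo-4-(phenylselanyl)cyclodec-1(10)-ene-4,8-dicarboxylate (C4 epimers) | O=C1CC[C@@H](C(=O)OC(C)(C)C)[C@](C)(CC2(c3ccoc3)OCCO2)/C=C/CCC1([Se]c4ccccc4)C(=O)OC(C)(C)C | intermediate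
34 | selenoxide of 33 | O=C1CC[C@@H](C(=O)OC(C)(C)C)[C@](C)(CC2(c3ccoc3)OCCO2)/C=C/CCC1([Se](=O)c4ccccc4)C(=O)OC(C)(C)C | intermediate
35 | di-tert-butyl (1(10)E,8R,9R)-9-{[2-(furan-3-yl)-1,3-dioxolan-2-yl]methyl}-9-methyl-5-oxocyclodeca-1(10),3-diene-4,8-dicarboxylate (C3=C4 geometry open) | O=C1CC[C@@H](C(=O)OC(C)(C)C)[C@](C)(CC2(c3ccoc3)OCCO2)/C=C/CC=C1C(=O)OC(C)(C)C | intermediate
36 | di-tert-butyl (1Z,3E,8R,9S)-9-{[2-(furan-3-yl)-1,3-dioxolan-2-yl]methyl}-9-methyl-5-oxocyclodeca-1,3-diene-4,8-dicarboxylate | O=C1CC[C@@H](C(=O)OC(C)(C)C)[C@](C)(CC2(c3ccoc3)OCCO2)C/C=C\C=C/1C(=O)OC(C)(C)C | intermediate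
37 | di-tert-butyl (1Z,3E,8R,9S)-9-{[2-(furan-3-yl)-1,3-dioxolan-2-yl]methyl}-9-methyl-5-methylidenecyclodeca-1,3-diene-4,8-dicarboxylate | C=C1CC[C@@H](C(=O)OC(C)(C)C)[C@](C)(CC2(c3ccoc3)OCCO2)C/C=C\C=C/1C(=O)OC(C)(C)C | intermediate
38 | (1Z,3E,8R,9S)-9-[2-(furan-3-yl)-2-oxoethyl]-9-methyl-5-methylidenecyclodeca-1,3-diene-4,8-dicarboxylic acid | C=C1CC[C@@H](C(=O)O)[C@](C)(CC(=O)c2ccoc2)C/C=C\C=C/1C(=O)O | target

**Step count and risks**

Total step count: 18. Longest linear sequence: 16 steps (1, 3–6, 8–18); steps 2 and 7 prepare the two selenium reagents.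

Steps most likely to fail:

1. Step 14 (key step). The free alkoxide may be consumed by cleavage of the carbinol, attack on an ester or anionic polymerisation of the acrylate before it rearranges. The fallback runs the same [3,3] shift without an anion. It sets out from 28, which is silylated (N-(trimethylsilyl)imidazole, CH2Cl2) to the trimethylsilyl ether of 28, F1. F1 is heated (toluene, 180 °C, sealed tube, BHT) in a thermal siloxy-Cope rearrangement to the ten-membered trimethylsilyl enol ether of 31, F2. Methanolysis (K2CO3, MeOH) then gives 31, where the route is rejoined.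

2. Step 8. Proton transfer from C10 of the hindered, easily enolised ketone to the bulky enolate, or reversal of the crowded aldol, may outpace C–C bond formation. The fallback adds the arm as a small vinyl nucleophile and sets out from 13. 2-Bromo-3,3-diethoxyprop-1-ene is lithiated (t-BuLi, THF, −78 °C), transmetalated with CeCl3 and added to 13 to give tert-butyl (1R,2R,3R,4S)-4-(3,3-diethoxyprop-1-en-2-yl)-2-(1,3-dioxolan-2-ylmethyl)-3-ethenyl-4-hydroxy-2-methylcyclohexane-1-carboxylate, F3. The acyclic allylic acetal is hydrolysed selectively (PPTS, wet acetone, 0 °C) to the 2-substituted acrolein, F4. Pinnick oxidation (NaClO2, NaH2PO4, 2-methylbut-2-ene, t-BuOH/H2O) gives the acrylic acid, F5. Esterification with tert-butyl 2,2,2-trichloroacetimidate returns to 21.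

3. Step 16. After the elimination the proton may return to C4 or C2 instead of C10, so that the alkene migration stops at a deconjugated keto ester or leaves mixed C3=C4 geometry, and the alkylidene keto ester may be degraded by the base. The fallback sets out from 35, isolated by leaving out DBU and washing out the amine cold. C1=C10 is then moved by hydride catalysis, RuHCl(CO)(PPh3)3 (cat.), toluene, 60 °C, which works by Ru–H addition and β-hydride elimination and never forms the dicarbonyl-stabilised anion. It returns to the route at 36.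

**Further compounds**

F1 | step 14 | tert-butyl (1R,2R,3R,4S)-4-[3-(tert-butoxy)-3-oxoprop-1-en-2-yl]-3-ethenyl-2-{[2-(furan-3-yl)-1,3-dioxolan-2-yl]methyl}-2-methyl-4-(trimethylsilyloxy)cyclohexane-1-carboxylate | C[Si](C)(C)O[C@@]1(C(=C)C(=O)OC(C)(C)C)CC[C@@H](C(=O)OC(C)(C)C)[C@](C)(CC2(c3ccoc3)OCCO2)[C@H]1C=C
F2 | step 14 | di-tert-butyl (1(10)E,8R,9R)-9-{[2-(furan-3-yl)-1,3-dioxolan-2-yl]methyl}-9-methyl-5-(trimethylsilyloxy)cyclodeca-1(10),4-diene-4,8-dicarboxylate | C[Si](C)(C)OC=1CC[C@@H](C(=O)OC(C)(C)C)[C@](C)(CC2(c3ccoc3)OCCO2)/C=C/CCC=1C(=O)OC(C)(C)C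
F3 | step 8 | tert-butyl (1R,2R,3R,4S)-4-(3,3-diethoxyprop-1-en-2-yl)-2-(1,3-dioxolan-2-ylmethyl)-3-ethenyl-4-hydroxy-2-methylcyclohexane-1-carboxylate | O[C@@]1(C(=C)C(OCC)OCC)CC[C@@H](C(=O)OC(C)(C)C)[C@](C)(CC2OCCO2)[C@H]1C=C
F4 | step 8 | tert-butyl (1R,2R,3R,4S)-2-(1,3-dioxolan-2-ylmethyl)-3-ethenyl-4-hydroxy-2-methyl-4-(3-oxoprop-1-en-2-yl)cyclohexane-1-carboxylate | O[C@@]1(C(=C)C=O)CC[C@@H](C(=O)OC(C)(C)C)[C@](C)(CC2OCCO2)[C@H]1C=C
F5 | step 8 | 2-[(1S,2R,3R,4R)-4-(tert-butoxycarbonyl)-3-(1,3-dioxolan-2-ylmethyl)-2-ethenyl-1-hydroxy-3-methylcyclohexyl]prop-2-enoic acid | O[C@@]1(C(=C)C(=O)O)CC[C@@H](C(=O)OC(C)(C)C)[C@](C)(CC2OCCO2)[C@H]1C=C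
F0 | step 16 | none | none
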